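**Plan**

- Retrosynthesis: the O-protecting groups and the C3 O-methyl group are removed first. Ring C is then cut at C3–C4 (α-ketol to dialdehyde) and at O1–C2 (aryl ether to a salicylaldehyde and an α-bromo arylacetate). The formyl carbon C4 is cut from C4a of ring A.
- Enabling feature: in ring C the aryl ketone C4 lies next to the oxygen-bearing C3 (an α-ketol). Once C3 is a formyl group, C2 beside it (benzylic, O-substituted) loses its configurational stability.
- Forward: ring A is made as a formylated phenol and ring B as an α-bromo arylacetate. They are joined at O1–C2, the chain is brought to the dialdehyde, and ring C closes last by C3–C4 bond formation.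
- Stereochemistry: C2 and C3 both arise in the ring closure, C3 from the chiral carbene and C2 by dynamic kinetic resolution of the racemising aldehyde. Neither is exposed to enolising base afterwards.
- Protecting groups: O6 and O3' are carried as benzyl ethers and O5 as the methyl ether chelated to the C4 carbonyl. One BCl3 step at the end frees the three phenols and leaves the C3, C7 and C4' methyl ethers.

Key step: step 8

Assumption: one enantiomer of the aminoindanol-derived triazolium salt is taken to deliver the (3R) carbinol; a test reaction settles which.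

**Route**

Step 1
Reactants: 1 4-(benzyloxy)-3,5-dimethoxybenzaldehyde
Product: 3 4-(benzyloxy)-3,5-dimethoxyphenol, via aryl formate 2 (not isolated)
Conditions: mCPBA, CH2Cl2, rt; aq. NaHCO3 wash; then K2CO3 (cat.), MeOH, rt
Reagents that add atoms: mCPBA (3-chloroperoxybenzoic acid), O=C(OO)c1cccc(Cl)c1
Why: Baeyer–Villiger (Dakin-type) oxidation of an electron-rich benzaldehyde proceeds with aryl migration, and mild methanolysis of the formate frees the phenol without touching the benzyl ether.

Step 2
Reactants: 3 4-(benzyloxy)-3,5-dimethoxyphenol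
Product: 4 3-(benzyloxy)-6-hydroxy-2,4-dimethoxybenzaldehyde
Conditions: MgCl2, Et3N, (CH2O)n, MeCN, reflux; aq. HCl work-up
Reagents that add atoms: paraformaldehyde (as formaldehyde), C=O
Why: the magnesium-phenoxide-directed ortho-formylation (Casnati–Skattebøl) places the formyl group only ortho to the hydroxyl, and since the two ortho positions are equivalent and the para position is blocked a single aldehyde should result.

Step 3
Reactants: 5 2-[3-(benzyloxy)-4-methoxyphenyl]acetic acid
Product: 6 methyl 2-[3-(benzyloxy)-4-methoxyphenyl]acetate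
Conditions: MeOH, H2SO4 (cat.), reflux
Reagents that add atoms: methanol, CO
Why: Fischer esterification of an arylacetic acid, to which the aryl benzyl ether is stable.

Step 4
Reactants: 6 methyl 2-[3-(benzyloxy)-4-methoxyphenyl]acetate
Product: 8 methyl 2-bromo-2-[3-(benzyloxy)-4-methoxyphenyl]acetate (racemic), via silyl ketene acetal 7 (not isolated)
Conditions: LiN(SiMe3)2, Me3SiCl, THF, −78 °C; then NBS, −78 → 0 °C
Reagents that add atoms: N-bromosuccinimide, O=C1CCC(=O)N1Br
Why: enolate bromination through the silyl ketene acetal puts bromine on the α-carbon only and avoids ring bromination of the electron-rich arene and radical attack on the benzyl ether; the new centre is racemic, as intended.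

Step 5
Reactants: 4 3-(benzyloxy)-6-hydroxy-2,4-dimethoxybenzaldehyde; 8 methyl 2-bromo-2-[3-(benzyloxy)-4-methoxyphenyl]acetate (racemic)
Product: 9 methyl 2-[4-(benzyloxy)-2-formyl-3,5-dimethoxyphenoxy]-2-[3-(benzyloxy)-4-methoxyphenyl]acetate (racemic)
Conditions: K2CO3, DMF, rt
Reagents that add atoms: none
Why: Williamson ether synthesis in which the phenoxide displaces the activated secondary benzylic bromide (SN2) to form the O1–C2 bond, the mild carbonate base at room temperature keeping the ester from enolising onto the hindered, electron-rich formyl group.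

Step 6
Reactants: 9 methyl 2-[4-(benzyloxy)-2-formyl-3,5-dimethoxyphenoxy]-2-[3-(benzyloxy)-4-methoxyphenyl]acetate (racemic)
Product: 10 2-[4-(benzyloxy)-2-(hydroxymethyl)-3,5-dimethoxyphenoxy]-2-[3-(benzyloxy)-4-methoxyphenyl]ethan-1-ol (racemic)
Conditions: LiAlH4, THF, 0 °C
Reagents that add atoms: none
Why: hydride reduction with LiAlH4 takes the ester and the formyl group to primary alcohols in one operation, so the aryl aldehyde needs no separate masking, and aryl, benzyl and benzylic ethers are inert.

Step 7
Reactants: 10 2-[4-(benzyloxy)-2-(hydroxymethyl)-3,5-dimethoxyphenoxy]-2-[3-(benzyloxy)-4-methoxyphenyl]ethan-1-ol (racemic)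
Product: 11 3-(benzyloxy)-6-{1-[3-(benzyloxy)-4-methoxyphenyl]-2-oxoethoxy}-2,4-dimethoxybenzaldehyde (racemic)
Conditions: Dess–Martin periodinane (2.4 equiv), CH2Cl2, 0 °C → rt; short silica plug, used at once
Reagents that add atoms: none
Why: Dess–Martin oxidation converts both primary alcohols to aldehydes under neutral conditions without over-oxidation, and the racemic α-aryl-α-aryloxy aldehyde is carried on at once to limit enol-derived decay.

Step 8
Reactants: 11 3-(benzyloxy)-6-{1-[3-(benzyloxy)-4-methoxyphenyl]-2-oxoethoxy}-2,4-dimethoxybenzaldehyde (racemic)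
Product: 12 (2R,3R)-6-(benzyloxy)-2-[3-(benzyloxy)-4-methoxyphenyl]-3-hydroxy-5,7-dimethoxy-2,3-dihydro-4H-chromen-4-one
Conditions: cis-2-(pentafluorophenyl)-5a,10b-dihydro-4H,6H-indeno[2,1-b][1,2,4]triazolo[4,3-d][1,4]oxazin-2-ium tetrafluoroborate (10 mol %, whichever enantiomer gives the (3R) carbinol), i-Pr2NEt (1 equiv), toluene, rt, Ar
Reagents that add atoms: none
Why: Proposed new method: the triazolylidene adds reversibly to the aryl formyl group of 11, proton transfer gives the Breslow intermediate (acyl-anion equivalent at C4), and this attacks the tethered aliphatic formyl carbon C3 in a 6-exo-trig closure of ring C before collapse of the adduct releases the carbene and the α-ketol. The closest known reactions are the chiral triazolium-catalysed intramolecular aldehyde–ketone benzoin that gives 3-hydroxychroman-4-ones, cross-benzoins in which α-branched α-heteroatom aldehydes serve only as acceptors, and carbene-catalysed dynamic kinetic resolutions of configurationally labile α-substituted carbonyl acceptors. C3 is set by the catalyst, whose indane wall shields one face of the Breslow intermediate so that the formyl group is attacked from a single face. C2 is set by dynamic kinetic resolution: its hydrogen, α to the formyl group, benzylic and oxygen-substituted, is exchanged quickly by the amine through the enol, and only the (R)-aldehyde reaches the chair-like transition state with the C2 aryl group equatorial and trans to the developing C3 oxygen, after which C2 is no longer α to an aldehyde and is fixed. The step needs the aryl aldehyde as donor and the aliphatic aldehyde as acceptor; this is secured by the tertiary α-carbon that hinders carbene addition at the aliphatic formyl group, by the benzylic and therefore more acidic carbinol C–H of the aryl adduct, by the small ortho substituents on the aryl aldehyde (a methoxy group and the tether oxygen), and by the low electrophilicity of the electron-rich aryl formyl group toward the competing 5-ring aldol of the enol.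

Step 9
Reactants: 12 (2R,3R)-6-(benzyloxy)-2-[3-(benzyloxy)-4-methoxyphenyl]-3-hydroxy-5,7-dimethoxy-2,3-dihydro-4H-chromen-4-one
Product: 13 (2R,3R)-6-(benzyloxy)-2-[3-(benzyloxy)-4-methoxyphenyl]-3,5,7-trimethoxy-2,3-dihydro-4H-chromen-4-one
Conditions: Me3OBF4, 1,8-bis(dimethylamino)naphthalene, 4 Å MS, CH2Cl2, rt
Reagents that add atoms: trimethyloxonium tetrafluoroborate, C[O+](C)C.F[B-](F)(F)F
Why: O-alkylation with Meerwein's salt buffered by a hindered, non-nucleophilic amine methylates the secondary hydroxyl without forming an alkoxide or enolate, so C2 and C3 keep their configuration and the α-ketol does not open or oxidise.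

Step 10
Reactants: 13 (2R,3R)-6-(benzyloxy)-2-[3-(benzyloxy)-4-methoxyphenyl]-3,5,7-trimethoxy-2,3-dihydro-4H-chromen-4-one
Product: 14 (2R,3R)-5,6-dihydroxy-2-(3-hydroxy-4-methoxyphenyl)-3,7-dimethoxy-2,3-dihydro-4H-chromen-4-one (CNP0393633.1)
Conditions: BCl3, C6HMe5, CH2Cl2, −78 → 0 °C; then H2O
Reagents that add atoms: none
Why: Lewis-acid ether cleavage in which BCl3 removes both aryl benzyl ethers at low temperature with pentamethylbenzene trapping the benzyl cation (Friedel–Crafts), and on warming cleaves only the C5 methyl ether, which chelates boron together with the C4 carbonyl, while the C7, C4' and aliphatic C3 methyl ethers lack this activation and a reversible opening at C2 would reclose to the trans isomer.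

**Compound list**

1 | 4-(benzyloxy)-3,5-dimethoxybenzaldehyde | COc1cc(C=O)cc(OC)c1OCc1ccccc1 | starting material
2 | 4-(benzyloxy)-3,5-dimethoxyphenyl formate, not isolated | COc1cc(OC=O)cc(OC)c1OCc1ccccc1 | intermediate
3 | 4-(benzyloxy)-3,5-dimethoxyphenol | COc1cc(O)cc(OC)c1OCc1ccccc1 | intermediate
4 | 3-(benzyloxy)-6-hydroxy-2,4-dimethoxybenzaldehyde | COc1cc(O)c(C=O)c(OC)c1OCc1ccccc1 | intermediate
5 | 2-[3-(benzyloxy)-4-methoxyphenyl]acetic acid | COc1ccc(CC(=O)O)cc1OCc1ccccc1 | starting material
6 | methyl 2-[3-(benzyloxy)-4-methoxyphenyl]acetate | COC(=O)Cc1ccc(OC)c(OCc2ccccc2)c1 | intermediate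
7 | {[2-(3-(benzyloxy)-4-methoxyphenyl)-1-methoxyethenyl]oxy}trimethylsilane (alkene geometry not defined), not isolated | COC(O[Si](C)(C)C)=Cc1ccc(OC)c(OCc2ccccc2)c1 | intermediate
8 | methyl 2-bromo-2-[3-(benzyloxy)-4-methoxyphenyl]acetate (racemic) | COC(=O)C(Br)c1ccc(OC)c(OCc2ccccc2)c1 | intermediate
9 | methyl 2-[4-(benzyloxy)-2-formyl-3,5-dimethoxyphenoxy]-2-[3-(benzyloxy)-4-methoxyphenyl]acetate (racemic) | COC(=O)C(Oc1cc(OC)c(OCc2ccccc2)c(OC)c1C=O)c1ccc(OC)c(OCc2ccccc2)c1 | intermediate
10 | 2-[4-(benzyloxy)-2-(hydroxymethyl)-3,5-dimethoxyphenoxy]-2-[3-(benzyloxy)-4-methoxyphenyl]ethan-1-ol (racemic) | OCC(Oc1cc(OC)c(OCc2ccccc2)c(OC)c1CO)c1ccc(OC)c(OCc2ccccc2)c1 | intermediate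
11 | 3-(benzyloxy)-6-{1-[3-(benzyloxy)-4-methoxyphenyl]-2-oxoethoxy}-2,4-dimethoxybenzaldehyde (racemic) | O=CC(Oc1cc(OC)c(OCc2ccccc2)c(OC)c1C=O)c1ccc(OC)c(OCc2ccccc2)c1 | intermediate
12 | (2R,3R)-6-(benzyloxy)-2-[3-(benzyloxy)-4-methoxyphenyl]-3-hydroxy-5,7-dimethoxy-2,3-dihydro-4H-chromen-4-one | COc1ccc([C@H]2Oc3cc(OC)c(OCc4ccccc4)c(OC)c3C(=O)[C@@H]2O)cc1OCc1ccccc1 | intermediate
13 | (2R,3R)-6-(benzyloxy)-2-[3-(benzyloxy)-4-methoxyphenyl]-3,5,7-trimethoxy-2,3-dihydro-4H-chromen-4-one | COc1ccc([C@H]2Oc3cc(OC)c(OCc4ccccc4)c(OC)c3C(=O)[C@@H]2OC)cc1OCc1ccccc1 | intermediate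
14 | (2R,3R)-5,6-dihydroxy-2-(3-hydroxy-4-methoxyphenyl)-3,7-dimethoxy-2,3-dihydro-4H-chromen-4-one | COc1ccc([C@H]2Oc3cc(OC)c(O)c(O)c3C(=O)[C@@H]2OC)cc1O | target

**Step count and risks**

Total step count: 10. Longest linear sequence: 8 steps (steps 1, 2, 5 to 10 from 1; equally steps 3 to 10 from 5).

Steps most likely to fail:

Step 8. The carbene may engage the aliphatic formyl group instead of the hindered aryl one, with expulsion of the aryloxide. The amine may also drive a 5-ring aldol of the enol onto the aryl formyl group faster than the benzoin, or racemisation at C2 may be too slow relative to cyclisation, which would erode diastereo- and enantioselectivity. The fallback uses known chemistry and closes ring C at O1–C2 instead; it sets out from 4 and comes back at 12: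
- Protection of the phenol of 4 with MOMCl and i-Pr2NEt gives 3-(benzyloxy)-2,4-dimethoxy-6-(methoxymethoxy)benzaldehyde F1.
- Addition of MeMgBr gives 1-[3-(benzyloxy)-2,4-dimethoxy-6-(methoxymethoxy)phenyl]ethan-1-ol F2, and Dess–Martin oxidation gives 1-[3-(benzyloxy)-2,4-dimethoxy-6-(methoxymethoxy)phenyl]ethan-1-one F3.
- Claisen–Schmidt condensation with commercial 3-(benzyloxy)-4-methoxybenzaldehyde (KOH, EtOH) gives (E)-1-[3-(benzyloxy)-2,4-dimethoxy-6-(methoxymethoxy)phenyl]-3-[3-(benzyloxy)-4-methoxyphenyl]prop-2-en-1-one F4.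
- Juliá–Colonna epoxidation (poly-L-leucine, urea–H2O2, DBU, THF) should give [3-(benzyloxy)-2,4-dimethoxy-6-(methoxymethoxy)phenyl]{(2R,3S)-3-[3-(benzyloxy)-4-methoxyphenyl]oxiran-2-yl}methanone F5.
- HCl in MeOH removes the MOM group, and the freed phenol opens the epoxide at the benzylic carbon with inversion to give 12.

Step 7. The α-aryl-α-aryloxy aldehyde may decay by enolisation, hydration or over-oxidation during the double oxidation, or a lactol may form between the first aldehyde and the remaining alcohol and be oxidised to a lactone. The fallback avoids the diol and the double oxidation; it sets out from 9 and comes back at 11: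
- Acetalisation of the aryl formyl group with HC(OMe)3 and pyridinium p-toluenesulfonate in MeOH gives methyl 2-[4-(benzyloxy)-2-(dimethoxymethyl)-3,5-dimethoxyphenoxy]-2-[3-(benzyloxy)-4-methoxyphenyl]acetate F6.
- Partial reduction of the α-alkoxy ester with i-Bu2AlH in toluene at −78 °C gives 2-[4-(benzyloxy)-2-(dimethoxymethyl)-3,5-dimethoxyphenoxy]-2-[3-(benzyloxy)-4-methoxyphenyl]acetaldehyde F7.
- Brief treatment with dilute aqueous acid (AcOH, THF, H2O) unmasks the electron-rich aryl acetal and gives 11.

Step 10. Conditions strong enough for the C5 demethylation may also remove the C3 or C7 methyl ether, or open ring C at C2 by Lewis-acid ionisation. The fallback separates the two deprotections; it sets out from 13 and comes back at 14: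
- Hydrogenolysis of both benzyl ethers (H2, Pd/C, EtOAc, rt) gives (2R,3R)-6-hydroxy-2-(3-hydroxy-4-methoxyphenyl)-3,5,7-trimethoxy-2,3-dihydro-4H-chromen-4-one F8.
- Chelation-controlled mono-demethylation of the C5 ether with AlCl3 in MeCN at rt gives 14.

**Further compounds**

F1 | step 8 | 3-(benzyloxy)-2,4-dimethoxy-6-(methoxymethoxy)benzaldehyde | COCOc1cc(OC)c(OCc2ccccc2)c(OC)c1C=O
F2 | step 8 | 1-[3-(benzyloxy)-2,4-dimethoxy-6-(methoxymethoxy)phenyl]ethan-1-ol (racemic) | COCOc1cc(OC)c(OCc2ccccc2)c(OC)c1C(C)O
F3 | step 8 | 1-[3-(benzyloxy)-2,4-dimethoxy-6-(methoxymethoxy)phenyl]ethan-1-one | COCOc1cc(OC)c(OCc2ccccc2)c(OC)c1C(C)=O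
F4 | step 8 | (E)-1-[3-(benzyloxy)-2,4-dimethoxy-6-(methoxymethoxy)phenyl]-3-[3-(benzyloxy)-4-methoxyphenyl]prop-2-en-1-one | COCOc1cc(OC)c(OCc2ccccc2)c(OC)c1C(=O)/C=C/c1ccc(OC)c(OCc2ccccc2)c1
F5 | step 8 | [3-(benzyloxy)-2,4-dimethoxy-6-(methoxymethoxy)phenyl]{(2R,3S)-3-[3-(benzyloxy)-4-methoxyphenyl]oxiran-2-yl}methanone | COCOc1cc(OC)c(OCc2ccccc2)c(OC)c1C(=O)[C@@H]3O[C@H]3c1ccc(OC)c(OCc2ccccc2)c1
F6 | step 7 | methyl 2-[4-(benzyloxy)-2-(dimethoxymethyl)-3,5-dimethoxyphenoxy]-2-[3-(benzyloxy)-4-methoxyphenyl]acetate (racemic) | COC(=O)C(Oc1cc(OC)c(OCc2ccccc2)c(OC)c1C(OC)OC)c1ccc(OC)c(OCc2ccccc2)c1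
F7 | step 7 | 2-[4-(benzyloxy)-2-(dimethoxymethyl)-3,5-dimethoxyphenoxy]-2-[3-(benzyloxy)-4-methoxyphenyl]acetaldehyde (racemic) | O=CC(Oc1cc(OC)c(OCc2ccccc2)c(OC)c1C(OC)OC)c1ccc(OC)c(OCc2ccccc2)c1
F8 | step 10 | (2R,3R)-6-hydroxy-2-(3-hydroxy-4-methoxyphenyl)-3,5,7-trimethoxy-2,3-dihydro-4H-chromen-4-one | COc1ccc([C@H]2Oc3cc(OC)c(O)c(OC)c3C(=O)[C@@H]2OC)cc1O
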